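Its constants belong to no real substance; the run is a simulation.

| setting | Saturday's | Monday's | Tuesday's | Sunday's |
|---|---|---|---|---|
| substrate | 0.20 M | 0.20 M | 0.20 M (fed, over 64.0 s) | 0.20 M |
| reagent | 0.190 M | 0.190 M | 0.190 M | 0.190 M |
| remark | one stirred flow tank at steady state, fed with the mixture as stated, mean residence time 80 s | a single well-mixed tank run continuously and read at steady state, 400 s in it on average | all but substrate at the start; substrate goes in evenly over 64.0 s, the run ends at 80 s | everything together in a closed stirred flask, run for 80 s |
| time |  |  | 80 s | 80 s |

    substrate + reagent → intermediate + released group (k1 = 0.0260 M⁻¹ s⁻¹)
    intermediate → product (k2 = 0.00454 s⁻¹)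

- the set-up with the highest amount of product at the outlet or at the end, in percent of the substrate put in ("none" if the first two lie within 2 percentage points) (Saturday's / Monday's / Tuesday's / Sunday's / none)
- amount of product at the outlet or at the end, in percent of the substrate put in, Saturday's
- amount of product at the outlet or at the end, in percent of the substrate put in, Monday's
- amount of product at the outlet or at the end, in percent of the substrate put in, Tuesday's
- amount of product at the outlet or at the end, in percent of the substrate put in, Sunday's

- the stated concentrations are those of everything mixed, before any reaction; amounts are the same in each set-up
- the feed brings no volume worth counting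
- run time (Tuesday's): 80 s

**Slow exit.** The intermediate leaves slowly: its mean lifetime L, one over the rate constant of the second step, is 220 s, longer than the 80 s of Saturday's tank and Sunday's flask.

**The puzzle.** Saturday's tank and Sunday's flask both allow 80 s, and Saturday's tank works throughout at its lowered outlet concentrations. It should therefore turn over less substrate than Sunday's flask, yet it should deliver more product.

**Fraction left.** In my reckoning, s is the fraction of substrate left, from the quadratic balance in each tank: 0.770 for Saturday's and 0.511 for Monday's. Treating the partners as equal gives 0.717 for Sunday's.

Of the substrate turned over, a steady tank keeps as intermediate the fraction one over one plus the ratio of mean residence time to L: 0.734 for Saturday's and 0.355 for Monday's. Sunday's flask, with the mean age of its intermediate taken as half the run, keeps the exponential of minus that age over L, or 0.834. Saturday's tank thus turns over less than Sunday's flask, but a larger part of that becomes product.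

Product comes to 6.14% for Saturday's, 31.6% for Monday's and 4.70% for Sunday's. This reckoning stops short of Tuesday's.

**The forecast.** It names Monday's, with 6.1%, 31.6%, 2.2% and 5% for Saturday's, Monday's, Tuesday's and Sunday's. It favours Saturday's over Sunday's because “its outlet includes material with long residence times”. Its Sunday's value stands above my reckoning.

**The result.** The simulation gives Monday's, with 6.14%, 31.6%, 2.31% and 5.02% in the same order. Monday's outlet carries 51.1% substrate and 17.4% intermediate. With a mean stay of 1.82 lifetimes, Monday's tank still keeps 0.355 of its turnover as intermediate, which is 17.4% of the charge.

**Later reading.** Tuesday's flask read at 3.0 min has 58% of its substrate left. Taking the mean age as half that time, L gives a kept fraction of 0.665 as intermediate, and so an estimate of 14.1% product. The computed flask holds 13.3% product and 28.4% intermediate.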